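The numbers of this flask are assumed, and the outcome is calculated.

A small charge of nucleophile does two jobs in these flasks, as partner of the electrophile and as sink for the acid set free, so I reckon how far it carries each one.

in all of them: electrophile 0.50 M; gas 29 mM (held); time 25 h
- west: nucleophile 0.600 M
- south-east: nucleophile 1.00 M
- north-west: nucleophile 0.780 M

    gas ⇌ free base, rate k1*(csat - [free base]) (k1 = 0.0295 min⁻¹, csat = 29 mM)
    nucleophile + acid set free ⇌ protonated nucleophile, settled at all times (K2 = 6390 M⁻¹)
    acid set free + target → side product (k3 = 2.87 × 10⁻⁴ M⁻¹ min⁻¹)
    free base ⇌ dormant form (K4 = 6.65, k4 = 7.81 × 10⁻⁴ min⁻¹)
    acid set free + free base ⇌ salt of the base (K5 = 44 M⁻¹, k5 = 0.00820 M⁻¹ min⁻¹)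
    electrophile + nucleophile → acid set free + target (k6 = 5.53 × 10⁻⁴ M⁻¹ min⁻¹)

- at the start none of free base is dissolved
- run time (west): 25 h

- part of the electrophile that has reacted at the end, west
- part of the electrophile that has reacted at the end, south-east
- part of the electrophile that has reacted at the end, north-west
- what raising the concentration of nucleophile from its lowest to its highest value here does to the part of the electrophile that has reacted (changes below 5 percentage points count as none) (no change / it falls / it rises)

In west at the start, the protonation constant times [nucleophile] is 3800, far above the 1.28 that the salt constant times saturated [free base] offers, so I send nearly all of the acid set free to protonated nucleophile and charge two nucleophiles to each electrophile that reacts. In west the reach 60.0%, the part of the electrophile that the nucleophile charge can convert at two nucleophiles each, lies below full conversion, which makes the nucleophile the limiting reagent there.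

That is the stopping end. The starting end is second order in [electrophile] and [nucleophile], and integrating with [nucleophile] falling by two per target joins them: conversion = r(1 − E)/(r − E). Here r is the reach, and E is the exponential of two electrophile charges less the nucleophile charge, times 5.53 × 10⁻⁴ M⁻¹ min⁻¹ and the time.

West has E = 1.39, which gives 29.8%. North-west has reach 78.0% and E = 1.20, which gives 37.2%. South-east has reach 100%, where the form collapses to y/(1 + y) with y = 0.829, the rate constant times the nucleophile charge and the time, giving 45.3%. I therefore expect a rise of 15 percentage points, more than the margin of 5 points.

The forecast, on the ground that “each electrophile reacted effectively removes two nucleophiles”, gives 29.9% for west, 45.3% for south-east and 37.2% for north-west, its west value a last digit off mine, and says it rises. The simulation gives 29.8% for west, 45.3% for south-east and 37.2% for north-west: it rises, by 16 points.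

In north-west at 25.0 h, the half-life of the electrophile by its own step is 51 h, longer than the run of 25 h, and conversion stands at 37.2% against a reach of 78.0%. West left for 250 h stands at 59.5%, level with its reach of 60.0%, with 2.07% of its nucleophile left.

The neighbour of north-west with 1.2 M of electrophile has reach 32.5%, and with E = 3.83 the same form gives 26.2%. That neighbour computes to 26.3%, with 19% of its nucleophile left.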